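**Retrosynthetic overview**

1. The target comes from hydrogenolysis of a pentabenzyl aryl ketone. That ketone is made by carbonylative alkyl Suzuki coupling of the ring D C3''-iodide with B-undecyl-9-BBN (from 1-undecene) and CO, which forms the C3''–C(=O) and C(=O)–CH2 bonds.
2. The strategy rests on ring D, the 2,4,6-trioxygenated phenyl ring on C4: C3'' and C5'' are interchanged by rotation about the C4–C1'' bond, and this ring is the most electron-rich one, so a single iodination marks the one acylation site.
3. The iodide comes from the pentabenzyl (2R,4S)-4-arylflavan. Its O1–C2 bond is closed by Mitsunobu inversion of a CBS-derived carbinol, which in turn comes from a Weinreb amide and 4-(benzyloxy)phenylmagnesium bromide.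
4. C4 is set by rhodium-catalysed asymmetric 1,4-addition of 2,4-bis(allyloxy)phenylboronic acid (ring A, from 4-bromoresorcinol) to 5,7-bis(benzyloxy)coumarin (from phloroglucinol). Opening the lactone and benzylating the freed phenol turns the coumarin benzo ring into ring D.
5. Ring order: the coumarin lactone ring first (temporary, opened later), then pyran ring C of the chroman. The key step closes no ring.

Key step: step 14

Remark: the sense of induction of the rhodium–(S)-SEGPHOS catalyst is assigned by analogy with simple coumarins; the configuration of the first adduct would be checked and the antipodal ligand used if it proved opposite.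

**Route**

Step 1
Reactants: 1 phloroglucinol; 2 ethyl propiolate
Product: 3 5,7-dihydroxy-2H-chromen-2-one (5,7-dihydroxycoumarin)
Conditions: ZnCl2, neat, 95 °C
Reagents that add atoms: none
Why: Lewis-acid-promoted hydroarylation of the propiolate by the symmetric triphenol followed by lactonisation (Pechmann-type coumarin synthesis); all three ring positions are equivalent, so one coumarin should result.

Step 2
Reactants: 3 5,7-dihydroxycoumarin
Product: 4 5,7-bis(benzyloxy)-2H-chromen-2-one
Conditions: BnBr, K2CO3, DMF, 60 °C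
Reagents that add atoms: benzyl bromide, BrCc1ccccc1
Why: Williamson etherification of both phenols; the lactone is inert to carbonate in an aprotic solvent.

Step 3
Reactants: 5 4-bromoresorcinol
Product: 6 2,4-bis(allyloxy)-1-bromobenzene
Conditions: allyl bromide, K2CO3, acetone, reflux
Reagents that add atoms: allyl bromide, C=CCBr
Why: Williamson etherification of both hydroxy groups, which avoids any regioselection between them and gives ethers orthogonal to benzyl.

Step 4
Reactants: 6 2,4-bis(allyloxy)-1-bromobenzene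
Product: 8 [2,4-bis(allyloxy)phenyl]boronic acid, via 2,4-bis(allyloxy)phenyllithium 7 (not isolated)
Conditions: n-BuLi, B(Oi-Pr)3 present from the start, THF/toluene, −78 °C; then 1 M HCl, 0 °C
Reagents that add atoms: triisopropyl borate, CC(C)OB(OC(C)C)OC(C)C; water, O
Why: Bromine–lithium exchange at −78 °C with in situ borate trapping outpaces carbolithiation of the ortho allyl ether, and hydrolysis of the borate gives the boronic acid.

Step 5
Reactants: 4 5,7-bis(benzyloxy)coumarin; 8 [2,4-bis(allyloxy)phenyl]boronic acid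
Product: 9 (S)-4-[2,4-bis(allyloxy)phenyl]-5,7-bis(benzyloxy)chroman-2-one
Conditions: Rh(acac)(C2H4)2 (3 mol %), (S)-SEGPHOS (3.3 mol %), 8 in excess added in portions, dioxane/H2O 10:1, 60 °C
Reagents that add atoms: none
Why: Hayashi–Miyaura asymmetric 1,4-addition, in which the aryl complex of monovalent rhodium formed by transmetallation adds across C3=C4 of the coumarin and water protonates the oxa-π-allyl; the (S)-bisphosphine shields one face of the planar lactone, so C4 should be formed as S, the sense known for 4-arylchroman-2-ones.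

Step 6
Reactants: 9 (S)-4-[2,4-bis(allyloxy)phenyl]-5,7-bis(benzyloxy)chroman-2-one
Product: 11 (S)-3-[2,4-bis(allyloxy)phenyl]-N-methoxy-N-methyl-3-[2,4,6-tris(benzyloxy)phenyl]propanamide, via phenolic Weinreb amide 10 (not isolated)
Conditions: MeNH(OMe)·HCl, i-PrMgCl (premixed), THF, −20 → 0 °C; aqueous work-up; then BnBr, K2CO3, DMF, rt
Reagents that add atoms: N,O-dimethylhydroxylamine hydrochloride, CNOC.Cl; benzyl bromide, BrCc1ccccc1
Why: Aminolysis of the aryl lactone by the magnesium amide (Weinreb amide formation) frees the ring D phenol, which is benzylated at once (Williamson) so that relactonisation cannot occur and ring D becomes the locally symmetric tris(benzyloxy)phenyl group; C3 is not touched.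

Step 7
Reactants: 11 Weinreb amide; 12 1-(benzyloxy)-4-bromobenzene
Product: 14 (S)-3-[2,4-bis(allyloxy)phenyl]-1-[4-(benzyloxy)phenyl]-3-[2,4,6-tris(benzyloxy)phenyl]propan-1-one, via 4-(benzyloxy)phenylmagnesium bromide 13 (not isolated)
Conditions: 12, Mg, THF, 40 °C; then 11, THF, 0 °C → rt; aq. NH4Cl
Reagents that add atoms: none
Why: Weinreb ketone synthesis; the chelated tetrahedral intermediate holds until work-up, so the aryl Grignard reagent adds once only.

Step 8
Reactants: 14 aryl ketone
Product: 15 (1S,3S)-3-[2,4-bis(allyloxy)phenyl]-1-[4-(benzyloxy)phenyl]-3-[2,4,6-tris(benzyloxy)phenyl]propan-1-ol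
Conditions: (R)-2-methyl-CBS-oxazaborolidine (20 mol %), catecholborane, toluene, −78 → −40 °C; then aq. NaOH work-up
Reagents that add atoms: none
Why: CBS reduction, in which the ketone binds the catalyst boron anti to its aryl group (the larger substituent) and hydride from the coordinated borane gives the (S)-carbinol under reagent control; catecholborane does not hydroborate the allyl ethers at this temperature.

Step 9
Reactants: 15 (1S,3S)-alcohol
Product: 16 4-{(1S,3S)-3-[4-(benzyloxy)phenyl]-3-hydroxy-1-[2,4,6-tris(benzyloxy)phenyl]propyl}benzene-1,3-diol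
Conditions: Pd(PPh3)4 (5 mol %), morpholine, THF, rt
Reagents that add atoms: none
Why: Tsuji–Trost-type deallylation, in which zerovalent palladium ionises the two allyl aryl ethers to π-allyl complexes that morpholine captures; the benzyl ethers and the carbinol are inert under these neutral conditions.

Step 10
Reactants: 16 triol
Product: 17 (2R,4S)-2-[4-(benzyloxy)phenyl]-4-[2,4,6-tris(benzyloxy)phenyl]chroman-7-ol
Conditions: PPh3, DIAD (betaine preformed), THF (0.01 M), 0 °C → rt
Reagents that add atoms: none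
Why: Intramolecular Mitsunobu etherification, in which only the ortho hydroxy group of the resorcinol ring can reach the activated carbinol (6-exo-tet) and SN2 displacement inverts the (S)-carbinol to C2 (R), trans to the C4 aryl group; a C2 epimer arising from ionisation of the electron-rich benzylic centre would be a diastereomer removable by chromatography.

Step 11
Reactants: 17 chroman-7-ol
Product: 18 (2R,4S)-7-(benzyloxy)-2-[4-(benzyloxy)phenyl]-4-[2,4,6-tris(benzyloxy)phenyl]chroman
Conditions: BnBr, K2CO3, DMF, rt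
Reagents that add atoms: benzyl bromide, BrCc1ccccc1
Why: Williamson etherification of the remaining phenol, so that ring A is no longer a free phenol ring when the electrophilic halogenation is run.

Step 12
Reactants: 18 pentabenzyl 4-arylflavan
Product: 19 (2R,4S)-7-(benzyloxy)-2-[4-(benzyloxy)phenyl]-4-[2,4,6-tris(benzyloxy)-3-iodophenyl]chroman
Conditions: NIS (1.0 equiv), CH2Cl2/MeCN, −20 → 0 °C, dark
Reagents that add atoms: N-iodosuccinimide, O=C1CCC(=O)N1I
Why: Electrophilic aromatic iodination at the ring on which three alkoxy donors converge (ring D) in preference to ring A with two; C3'' and C5'' are equivalent, so one mono-iodide should form, and the acid-free conditions spare the C2 benzylic ether.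

Step 13
Reactants: 20 1-undecene
Product: 21 9-undecyl-9-borabicyclo[3.3.1]nonane (used as its THF solution)
Conditions: 9-BBN (0.5 M in THF), 0 °C → rt
Reagents that add atoms: 9-borabicyclo[3.3.1]nonane, [H]B1C2CCCC1CCC2
Why: Anti-Markovnikov hydroboration of the terminal alkene places boron on the primary carbon.

Step 14
Reactants: 19 aryl iodide; 21 9-undecyl-9-borabicyclo[3.3.1]nonane; 22 carbon monoxide
Product: 23 1-{2,4,6-tris(benzyloxy)-3-[(2R,4S)-7-(benzyloxy)-2-(4-(benzyloxy)phenyl)chroman-4-yl]phenyl}dodecan-1-one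
Conditions: Pd(PPh3)4 (10 mol %), K3PO4 (3 equiv), CO (1 atm), dioxane/THF, 60 °C
Reagents that add atoms: none
Why: Zerovalent palladium inserts into the C3''–I bond of 19, CO inserts into the hindered aryl–palladium bond to give an aroyl complex, the phosphate-activated borate of 21 transfers its primary undecyl group while the bicyclic boron ligand stays on boron, and reductive elimination forms both the C3''–C(=O) and the C(=O)–CH2 bonds. This is the carbonylative Suzuki–Miyaura coupling of aryl iodides with B-alkyl-9-BBN reagents, a known reaction type. No ring is closed and no stereocentre is formed; C2 and C4 are left alone because the medium is basic and free of Lewis acid, unlike a Friedel–Crafts acylation. The selectivity needed is carbonylative over direct alkyl–aryl coupling; it is secured by the two benzyloxy groups flanking the palladium-bearing carbon, which slow transmetallation at the arylpalladium stage so that CO insertion comes first, and by keeping a CO atmosphere throughout. A single acylation at a single position is secured by the one iodine of 19, C3'' and C5'' being equivalent.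

Step 15
Reactants: 23 pentabenzyl ketone
Product: 24 1-{2,4,6-trihydroxy-3-[(2R,4S)-7-hydroxy-2-(4-hydroxyphenyl)chroman-4-yl]phenyl}dodecan-1-one (target)
Conditions: H2 (1 atm), 10% Pd on carbon, THF/MeOH, rt, stopped when uptake ceases
Reagents that add atoms: none
Why: Hydrogenolysis of the five benzyl ethers; the aryl ketone, which becomes a hydrogen-bonded ortho-hydroxyaryl ketone, and the cyclic C2–O1 ether should react more slowly than the benzyl ethers under these mild conditions.

**Compound list**

1 | phloroglucinol | Oc1cc(O)cc(O)c1 | starting material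
2 | ethyl propiolate | CCOC(=O)C#C | starting material
3 | 5,7-dihydroxy-2H-chromen-2-one | O=C1C=Cc2c(O)cc(O)cc2O1 | intermediate
4 | 5,7-bis(benzyloxy)-2H-chromen-2-one | O=C1C=Cc2c(OCc3ccccc3)cc(OCc3ccccc3)cc2O1 | intermediate
5 | 4-bromoresorcinol | Oc1ccc(Br)c(O)c1 | starting material
6 | 2,4-bis(allyloxy)-1-bromobenzene | C=CCOc1ccc(Br)c(OCC=C)c1 | intermediate
7 | 2,4-bis(allyloxy)phenyllithium | [Li]c1ccc(OCC=C)cc1OCC=C | intermediate
8 | [2,4-bis(allyloxy)phenyl]boronic acid | OB(O)c1ccc(OCC=C)cc1OCC=C | intermediate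
9 | (S)-4-[2,4-bis(allyloxy)phenyl]-5,7-bis(benzyloxy)chroman-2-one | O=C1C[C@@H](c2ccc(OCC=C)cc2OCC=C)c2c(OCc3ccccc3)cc(OCc3ccccc3)cc2O1 | intermediate
10 | (S)-3-[2,4-bis(allyloxy)phenyl]-3-[2,4-bis(benzyloxy)-6-hydroxyphenyl]-N-methoxy-N-methylpropanamide | CON(C)C(=O)C[C@@H](c1ccc(OCC=C)cc1OCC=C)c1c(O)cc(OCc2ccccc2)cc1OCc1ccccc1 | intermediate
11 | (S)-3-[2,4-bis(allyloxy)phenyl]-N-methoxy-N-methyl-3-[2,4,6-tris(benzyloxy)phenyl]propanamide | CON(C)C(=O)C[C@@H](c1ccc(OCC=C)cc1OCC=C)c1c(OCc2ccccc2)cc(OCc2ccccc2)cc1OCc1ccccc1 | intermediate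
12 | 1-(benzyloxy)-4-bromobenzene | Brc1ccc(OCc2ccccc2)cc1 | starting material
13 | 4-(benzyloxy)phenylmagnesium bromide | Br[Mg]c1ccc(OCc2ccccc2)cc1 | intermediate
14 | (S)-3-[2,4-bis(allyloxy)phenyl]-1-[4-(benzyloxy)phenyl]-3-[2,4,6-tris(benzyloxy)phenyl]propan-1-one | O=C(C[C@@H](c1ccc(OCC=C)cc1OCC=C)c1c(OCc2ccccc2)cc(OCc2ccccc2)cc1OCc1ccccc1)c1ccc(OCc2ccccc2)cc1 | intermediate
15 | (1S,3S)-3-[2,4-bis(allyloxy)phenyl]-1-[4-(benzyloxy)phenyl]-3-[2,4,6-tris(benzyloxy)phenyl]propan-1-ol | O[C@@H](C[C@@H](c1ccc(OCC=C)cc1OCC=C)c1c(OCc2ccccc2)cc(OCc2ccccc2)cc1OCc1ccccc1)c1ccc(OCc2ccccc2)cc1 | intermediate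
16 | 4-{(1S,3S)-3-[4-(benzyloxy)phenyl]-3-hydroxy-1-[2,4,6-tris(benzyloxy)phenyl]propyl}benzene-1,3-diol | O[C@@H](C[C@@H](c1ccc(O)cc1O)c1c(OCc2ccccc2)cc(OCc2ccccc2)cc1OCc1ccccc1)c1ccc(OCc2ccccc2)cc1 | intermediate
17 | (2R,4S)-2-[4-(benzyloxy)phenyl]-4-[2,4,6-tris(benzyloxy)phenyl]chroman-7-ol | c1ccccc1COc1cc(OCc2ccccc2)c([C@H]2C[C@H](c3ccc(OCc4ccccc4)cc3)Oc3cc(O)ccc32)c(OCc2ccccc2)c1 | intermediate
18 | (2R,4S)-7-(benzyloxy)-2-[4-(benzyloxy)phenyl]-4-[2,4,6-tris(benzyloxy)phenyl]chroman | c1ccccc1COc1cc(OCc2ccccc2)c([C@H]2C[C@H](c3ccc(OCc4ccccc4)cc3)Oc3cc(OCc4ccccc4)ccc32)c(OCc2ccccc2)c1 | intermediate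
19 | (2R,4S)-7-(benzyloxy)-2-[4-(benzyloxy)phenyl]-4-[2,4,6-tris(benzyloxy)-3-iodophenyl]chroman | c1ccccc1COc1c(I)c(OCc2ccccc2)c([C@H]2C[C@H](c3ccc(OCc4ccccc4)cc3)Oc3cc(OCc4ccccc4)ccc32)c(OCc2ccccc2)c1 | intermediate
20 | 1-undecene | C=CCCCCCCCCC | starting material
21 | 9-undecyl-9-borabicyclo[3.3.1]nonane | CCCCCCCCCCCB1C2CCCC1CCC2 | intermediate
22 | carbon monoxide | [C-]#[O+] | starting material
23 | 1-{2,4,6-tris(benzyloxy)-3-[(2R,4S)-7-(benzyloxy)-2-(4-(benzyloxy)phenyl)chroman-4-yl]phenyl}dodecan-1-one | CCCCCCCCCCCC(=O)c1c(OCc2ccccc2)cc(OCc2ccccc2)c([C@H]2C[C@H](c3ccc(OCc4ccccc4)cc3)Oc3cc(OCc4ccccc4)ccc32)c1OCc1ccccc1 | intermediate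
24 | 1-{2,4,6-trihydroxy-3-[(2R,4S)-7-hydroxy-2-(4-hydroxyphenyl)chroman-4-yl]phenyl}dodecan-1-one | CCCCCCCCCCCC(=O)c1c(O)cc(O)c([C@H]2C[C@H](c3ccc(O)cc3)Oc3cc(O)ccc32)c1O | target

**Step count**

Total steps: 15. Longest linear sequence: 12 steps (steps 3 to 12, 14 and 15 from 4-bromoresorcinol; equally steps 1, 2, 5 to 12, 14 and 15 from phloroglucinol).

**Steps most likely to fail**

Step 14 (carbonylative coupling). Oxidative addition into the doubly flanked, electron-rich C3''–I bond may be slow under a CO atmosphere, and undecyl transfer before CO insertion or reduction of the C–I bond may compete. The fallback sets out from iodide 19 and makes the ketone by polar chemistry. Iodine–magnesium exchange (i-PrMgCl·LiCl, THF, −20 → 0 °C) gives the arylmagnesium chloride F1, which is added to dodecanal to give the secondary benzylic alcohol F2 as a mixture of carbinol epimers. Dess–Martin oxidation (CH2Cl2, NaHCO3, rt) then returns to the route at ketone 23.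

Step 5 (asymmetric 1,4-addition). Carbometallation at the peri-hindered, electron-rich C4 of the coumarin may be outrun by protodeboronation of the ortho-alkoxy boronic acid, or face selection may be incomplete. The fallback sets out from bromide 6 and coumarin 4 and forms C4 without asymmetric catalysis. Bromide 6 and Mg in THF give 2,4-bis(allyloxy)phenylmagnesium bromide F3, which is added to 4 under CuBr·SMe2 catalysis (THF, −40 → 0 °C) to give the racemic lactone F4. Preparative chromatography on a chiral stationary phase separates the (S)-enantiomer, which is compound 9 where the route is rejoined, from the (R)-enantiomer F5.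

Step 12 (mono-iodination). Iodination may be shared between ring D and C6 of ring A, or run on to a di-iodide. The fallback sets out from phenol 17 and switches ring A off electronically before halogenation. Acetylation (Ac2O, pyridine) gives the 7-acetate F6, whose ring A is far less nucleophilic than the tris(benzyloxy) ring D. N-Iodosuccinimide then gives the iodo acetate F7, methanolysis (catalytic K2CO3, MeOH/THF) frees the 7-hydroxy iodide F8, and benzylation (BnBr, K2CO3, DMF) returns to the route at 19, bypassing 18.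

**Further compounds**

F1 | step 14 | {2,4,6-tris(benzyloxy)-3-[(2R,4S)-7-(benzyloxy)-2-(4-(benzyloxy)phenyl)chroman-4-yl]phenyl}magnesium chloride | c1ccccc1COc1c([Mg]Cl)c(OCc2ccccc2)c([C@H]2C[C@H](c3ccc(OCc4ccccc4)cc3)Oc3cc(OCc4ccccc4)ccc32)c(OCc2ccccc2)c1
F2 | step 14 | 1-{2,4,6-tris(benzyloxy)-3-[(2R,4S)-7-(benzyloxy)-2-(4-(benzyloxy)phenyl)chroman-4-yl]phenyl}dodecan-1-ol (carbinol epimers) | CCCCCCCCCCCC(O)c1c(OCc2ccccc2)cc(OCc2ccccc2)c([C@H]2C[C@H](c3ccc(OCc4ccccc4)cc3)Oc3cc(OCc4ccccc4)ccc32)c1OCc1ccccc1
F3 | step 5 | 2,4-bis(allyloxy)phenylmagnesium bromide | Br[Mg]c1ccc(OCC=C)cc1OCC=C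
F4 | step 5 | racemic 4-[2,4-bis(allyloxy)phenyl]-5,7-bis(benzyloxy)chroman-2-one | O=C1CC(c2ccc(OCC=C)cc2OCC=C)c2c(OCc3ccccc3)cc(OCc3ccccc3)cc2O1
F5 | step 5 | (R)-4-[2,4-bis(allyloxy)phenyl]-5,7-bis(benzyloxy)chroman-2-one | O=C1C[C@H](c2ccc(OCC=C)cc2OCC=C)c2c(OCc3ccccc3)cc(OCc3ccccc3)cc2O1
F6 | step 12 | (2R,4S)-2-[4-(benzyloxy)phenyl]-4-[2,4,6-tris(benzyloxy)phenyl]chroman-7-yl acetate | c1ccccc1COc1cc(OCc2ccccc2)c([C@H]2C[C@H](c3ccc(OCc4ccccc4)cc3)Oc3cc(OC(C)=O)ccc32)c(OCc2ccccc2)c1
F7 | step 12 | (2R,4S)-2-[4-(benzyloxy)phenyl]-4-[2,4,6-tris(benzyloxy)-3-iodophenyl]chroman-7-yl acetate | c1ccccc1COc1c(I)c(OCc2ccccc2)c([C@H]2C[C@H](c3ccc(OCc4ccccc4)cc3)Oc3cc(OC(C)=O)ccc32)c(OCc2ccccc2)c1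
F8 | step 12 | (2R,4S)-2-[4-(benzyloxy)phenyl]-4-[2,4,6-tris(benzyloxy)-3-iodophenyl]chroman-7-ol | c1ccccc1COc1c(I)c(OCc2ccccc2)c([C@H]2C[C@H](c3ccc(OCc4ccccc4)cc3)Oc3cc(O)ccc32)c(OCc2ccccc2)c1
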